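The constants used here were drawn at random within sensible limits; the flask was simulated.

If starting material must dissolve before it can couple, the next charge of coupling partner hangs on how far the solution fills.

solid substrate 0.062 M; coupling partner 1.30 equiv; time 2.5 min

    starting material + coupling partner ⇌ target + released group (K1 = 0.51, k1 = 0.080 M⁻¹ s⁻¹)
    solid substrate ⇌ starting material, rate k2*(cs2 - [starting material]) while solid is left; crystals form when [starting material] > cs2 (cs2 = 21 mM, k2 = 0.0074 s⁻¹)
    target → over-reaction product (k3 = 0.0023 s⁻¹)
    coupling partner + target ⇌ idle adduct, settled at all times (K4 = 6.0 M⁻¹)

- amounts and yields of target count idle adduct too
- given per volume of solution although it is solid: solid substrate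
- at the start none of the solid substrate is in solution
- starting material means what is dissolved; the solid is not counted in it
- run time (flask): 2.5 min

- the target and idle adduct together standing at 2.5 min, as a percentage of the solid substrate charged
- concentration of starting material in solution at 2.5 min, in percent of saturation

1. I hold the coupling partner at its charge, which makes coupling pseudo-first-order in starting material with coefficient 0.00645 s⁻¹, close to the dissolution coefficient 0.0074 s⁻¹.

2. 53.4 % is the held level, the fraction of saturation at which dissolving just replaces what coupling takes; with the coupling partner held and the way back left out, it is the dissolution coefficient over the sum of the two coefficients.

3. The solution approaches that level with a lag of 72.2 s, the inverse of the same sum, and 2.5 min is longer than this lag, so by my reckoning it has covered 87.5 % of the way and stands near 46.7 % of saturation.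

4. Integrating that rise, and leaving out the way back, I get 6.28 mM of coupling.

5. The small correction is over-reaction, which acts on free target, a share of 67.4 %; it costs 0.559 mM, so I commit to 9.23 % of the solid charged.

6. At the held level coupling takes about half of what dissolving delivers into an empty solution, and by the formula of step 2 a larger coupling coefficient lowers the held level and raises that share, so I leave the solid charge as it is and raise the coupling partner to 5.20 equiv next.

The forecast says 8.9 % and 48 %, with the dissolved substrate moving “toward a pseudo-steady level near half of saturation”.

This flask gives 8.71 % of target and idle adduct together, with starting material at 48.1 % of saturation, 90.1 % of the held level. In this flask dissolving runs throughout, half its turnover done by 1.04 min and 74.2 % still solid at 2.5 min, while coupling trails it, half its turnover done by 1.58 min. For the flask with 5.20 equiv of coupling partner, the held level is 22.3 % and the lag 30.1 s, which gives 14.5 mM of coupling; that flask holds 0.0140 M of released group and 21.4 % of target and idle adduct together.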